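## Structural features

The target is a 2H-chromene in which a benzene ring (ring A) is fused through C4a–C8a to a pyran ring (ring B) made up of O1, the sp3 carbon C2 and the C3=C4 double bond. Ring A carries an acetyl group at C6 and a hydrogen-bonded hydroxyl group at C7, ortho to each other, with C6 para to the O1-bearing C8a and C7 para to C4a. C2 is the only stereocentre, has the (R) configuration, is fully substituted (O1, C3, CH3, CH2O) and has no neighbouring stereocentre, so nothing in the molecule can relay its configuration. Its CH2O arm is a neopentyl-type primary alcohol esterified with (E)-4-hydroxy-3-methoxycinnamic acid. The fragile elements are the 2H-chromene itself, which can open by a reversible oxa-6π electrocyclic reaction under heat or light to an achiral o-quinone methide and so lose C2, the acid-sensitive styrene-type C3=C4 bond, and the cinnamate ester and two phenols, which limit the use of base and nucleophiles. The real difficulty is the oxygen-bearing quaternary centre, where a catalyst has to tell CH3 from CH2O. The key step exploits the position of C4 on C4a, ortho to the O1-bearing C8a: C4 can be the formyl carbon of a salicylaldehyde, while C2 and C3 arrive as the β- and α-carbons of an enal whose carbonyl carbon stays on C3 as a formyl group to be removed afterwards.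

## Logic of the disconnections

**18 to 17.** The O–acetyl bond of the cinnamate phenol is cut. The phenol of the acid half must be masked during esterification so that it cannot acylate itself. The forward step must cleave an aryl acetate faster than the alkyl cinnamate and must stay mild enough for the chromene.

**17 to 14 and 16 (16 from 15).** The acyl C–O bond of the ester is cut. This is the most convergent cut and gives two halves of similar size, one of them a single step from a commercial acid. The forward step must acylate a neopentyl-type primary alcohol in the presence of the C7 phenol, which is deactivated by its hydrogen bond to the acetyl group.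

**14 to 13.** The O–Si bond is restored. The silyl ether carries the primary oxygen through the enal synthesis and the annulation. The forward step must be a buffered fluoride cleavage that leaves the phenol and ketone alone.

**13 to 12.** A formyl group is added back at C3 (C3–CHO bond). This converts the chromene into the product type of an oxa-Michael–aldol condensation. The forward step must remove the carbonyl carbon without opening the chromene thermally and without touching the acetyl ketone.

**12 to 4 and 9.** O1–C2 and C3–C4 are cut. Ring B, the stereocentre and two skeletal bonds then come from two achiral pieces in one operation, and the formyl carbon of 4 fixes the linear 6-acetyl-7-hydroxy pattern. The forward step needs catalyst control at a β,β-disubstituted enal, geometrically pure 9, and discrimination between the two phenols and between the two carbonyl groups of 4. The C7-type hydroxyl is left free on purpose: it is hydrogen-bonded to the acetyl group and has no aldehyde next to it.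

**4 to 1 and 2 (through 3).** The aryl C5–C(acyl) bond is cut. A bromine at C5 fixes the position of the acetyl group with certainty. Direct electrophilic acylation of the bromine-free parent of 1, a deactivated and Lewis-acid-sensitive substrate, would be uncertain in both yield and position. The forward step must be a cross-coupling that tolerates two free phenols and a formyl group.

**9 to 8 to 7 to 5 and 6.** The C2=C3 bond of the enal is cut by olefination logic, followed by two oxidation-level adjustments. Both building blocks are commercial. The forward sequence must deliver a single (E) isomer, because the configuration of C2 in 12 depends on the geometry of 9.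

## Other disconnections considered

**Alternative 1:** The cut removes C4 as a one-carbon unit. Bonds C3–C4 and C4–C4a are broken, contracting ring B to the furanone of the enantioenriched benzofuran-3(2H)-one A2. In the forward direction the diazo reagent trimethylsilyldiazomethane A3, activated by the Lewis acid Sc(OTf)3 A4, would add to the C3 ketone of A2. The aryl carbon would migrate to the diazo carbon with extrusion of the diazo nitrogen, and protodesilylation would leave the chroman-3-one A1 (a Tiffeneau–Demjanov-type homologation).
- In its favour: the quaternary centre is made beforehand at the α-position of a five-membered aryl ketone, where catalytic asymmetric α-functionalisation has closer precedent than an oxa-Michael addition to a β,β-disubstituted enal. The ring expansion does not touch that centre. On precedent for the stereo-setting step, and on avoiding a hot decarbonylation of a chromene, this alternative is the better of the two.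
- Against it here: A1 has neither the C6 acetyl group nor a free C7 hydroxyl, and its C3 ketone is at the wrong oxidation level. After the key step it would need a hydride reduction, a dehydration, a Friedel–Crafts acetylation on ring A, a methyl ether cleavage and then the same three end-game steps, plus the asymmetric synthesis of A2. The dehydration can only go towards C4, which is a point in its favour.
- Structure: the chosen plan fixes the acetyl position from the start, whereas the alternative relies on a late acetylation going para to O1; the chosen plan is better there.
- Mechanism: the alternative carries less stereochemical risk but adds a migration-selectivity risk (aryl against the oxygen-bearing quaternary carbon, and single against double insertion).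
- Step economy: it is clearly longer, an estimated fourteen or more steps against ten.

**Alternative 2:** The cut is at C2–C3 and O1–C2. In the forward direction a chiral primary amine–thiourea with an acid cocatalyst would condense one acetyl group of the symmetric 4,6-diacetylresorcinol A6 with ketone 5 (aldol condensation, C2–C3). A 6-endo-trig oxa-Michael addition (O1–C2) would then close the chroman-4-one A5.
- In its favour: A6 and 5 are both commercial, so the key step is the first step. No carbon has to be excised, and A5 already carries the acetyl group, the free hydroxyl and the (R) centre.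
- Step economy: after A5 a ketone reduction, a dehydration and the same end game would follow, about seven steps in all. On step count this alternative is better than the chosen plan.
- Stereochemical problem: it is equal to the chosen plan, since the catalyst must again distinguish CH3 from CH2O at a fully substituted carbon without close precedent.
- Against it here: the oxa-Michael step is reversible, and A5 keeps an acidic C3–H next to a phenoxide leaving group that is stabilised by the para acetyl group. A5 could therefore racemise by retro-oxa-Michael opening, whereas 12 is locked once water is lost.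
- Further weaknesses: the two identical acetyl/hydroxyl pairs invite double annulation, ketone 5 can form an enamine on either side, and the later reduction must select the C4 ketone beside the C6 acetyl ketone.
- Comparison: shorter and free of the decarbonylation, but weaker in configurational stability and chemoselectivity.

**Alternative 3:** The cut is at C4–C4a and C8a–O1. In the forward direction the catalyst Pd(dppf)Cl2 A10 and the base Cs2CO3 A11 would couple the aryl bromide A8 with the Z-alkenylboron unit of the enantiopure oxaborole A9 (Suzuki–Miyaura coupling). The liberated tertiary alkoxide would then displace the neighbouring fluoride, which is activated by the para acetyl group (SNAr), closing ring B to give A7.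
- In its favour: the annulation creates no stereocentre, because C2 is carried in from A9. Its outcome does not depend on facial selectivity, and each elementary step has close precedent. On certainty of the ring-forming step this alternative is better than the chosen plan.
- It needs no formyl removal and no rhodium, so thermal stress on the chromene is lower; it is better on this point too.
- Regiochemistry is fixed by the positions of bromine and fluorine, which is equal to the chosen plan.
- Against it here: A9 has to be made enantiopure, for example from the tertiary propargylic alcohol A12 by Z-selective hydroboration. A12 in turn needs an enantioselective alkynylation of ketone 5 or a resolution, so the CH3/CH2O discrimination is moved upstream into a multi-step fragment synthesis and not removed.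
- A8 carries a methoxymethyl ether whose acidic removal late in the sequence meets an acid-sensitive chromene and adds steps.
- Step economy: estimated eleven to thirteen steps against ten, so worse.

Key step: step 5

Assumption: the facial course of the new oxa-Michael step is taken to follow the usual steric-shielding model of diarylprolinol silyl ether iminium ions. On that model (R)-2-[diphenyl(trimethylsilyloxy)methyl]pyrrolidine (C[Si](C)(C)OC(c1ccccc1)(c1ccccc1)[C@H]1CCCN1) with the (E)-enal gives the (R)-chromene. If the sense proved opposite, the enantiomeric amine would be used. The descriptor of C2 is (R) in 12, 13, 14, 17 and 18 alike, because the order O1 > CH2O > C3 > CH3 holds throughout.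

## Route

**Step 1**
Reactants: 1 5-bromo-2,4-dihydroxybenzaldehyde; 2 tributyl(1-ethoxyvinyl)stannane
Product: 4 5-acetyl-2,4-dihydroxybenzaldehyde, via enol ether 3 (not isolated)
Conditions: PdCl2(PPh3)2 (5 mol %), 1,4-dioxane, 100 °C; then 2 M HCl, rt
Reagents that add atoms: water, O
Why: Migita–Kosugi–Stille coupling (zerovalent palladium formed in the flask) of the aryl bromide with the α-ethoxyvinylstannane, an acetyl anion equivalent, tolerates free phenols and the formyl group; dilute acid then hydrolyses enol ether 3 to the methyl ketone, so the acetyl group enters exactly at the carbon that carried bromine.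

**Step 2**
Reactants: 5 1-(tert-butyldimethylsilyloxy)propan-2-one; 6 triethyl phosphonoacetate
Product: 7 ethyl (E)-4-(tert-butyldimethylsilyloxy)-3-methylbut-2-enoate
Conditions: NaH, THF, 0 °C → rt; chromatography to remove the minor (Z) isomer
Reagents that add atoms: none
Why: Horner–Wadsworth–Emmons olefination of a ketone with a stabilised phosphonate anion should place the ester trans to the larger silyloxymethyl group; the minor (Z) isomer is removed here (or at 8) and the geometry confirmed by NOE, because the key step depends on it.

**Step 3**
Reactants: 7 ethyl (E)-4-(tert-butyldimethylsilyloxy)-3-methylbut-2-enoate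
Product: 8 (E)-4-(tert-butyldimethylsilyloxy)-3-methylbut-2-en-1-ol
Conditions: i-Bu2AlH (2.2 equiv), CH2Cl2, −78 → 0 °C; aq. KNaC4H4O6 (potassium sodium tartrate)
Reagents that add atoms: none
Why: 1,2-reduction of the α,β-unsaturated ester by the aluminium hydride gives the allylic alcohol without touching the double-bond geometry or the silyl ether.

**Step 4**
Reactants: 8 (E)-4-(tert-butyldimethylsilyloxy)-3-methylbut-2-en-1-ol
Product: 9 (E)-4-(tert-butyldimethylsilyloxy)-3-methylbut-2-enal
Conditions: MnO2 (10 equiv), CH2Cl2, rt, dark
Reagents that add atoms: none
Why: Heterogeneous MnO2 oxidation is selective for allylic alcohols, stops at the aldehyde and is neutral, so the (E) geometry should be retained; 9 is used promptly.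

**Step 5**
Reactants: 4 5-acetyl-2,4-dihydroxybenzaldehyde; 9 (E)-4-(tert-butyldimethylsilyloxy)-3-methylbut-2-enal
Product: 12 (R)-6-acetyl-2-[(tert-butyldimethylsilyloxy)methyl]-7-hydroxy-2-methyl-2H-chromene-3-carbaldehyde, via iminium ion 10 (not isolated), via enamine 11 (not isolated)
Conditions: (R)-2-[diphenyl(trimethylsilyloxy)methyl]pyrrolidine (20 mol %), 2-nitrobenzoic acid (20 mol %), 4 Å MS, PhMe, 0 °C → rt, dark
Reagents that add atoms: none
Why: Proposed new method: the amine and 9 condense to the (E,E)-iminium ion 10, the formyl-flanked 2-OH of 4 adds to its β-carbon (O1–C2) to give enamine 11, the enamine carbon attacks the neighbouring formyl group (C3–C4), and loss of water with hydrolysis of the product iminium ion releases 12 and the catalyst. The closest known reaction type is the diarylprolinol silyl ether-catalysed oxa-Michael–aldol condensation of salicylaldehydes with β-monosubstituted enals; base-mediated racemic versions with β,β-disubstituted enals and iminium additions of carbon nucleophiles that create quaternary centres are known, but an enantioselective oxa-Michael–aldol sequence at a β,β-disubstituted enal is not. The pyran ring closes in the aldol event, a 6-exo-trig addition of the enamine to the aldehyde, which the following dehydration makes irreversible. C2 is set under catalyst control: the diphenyl(trimethylsilyloxy)methyl group covers one face of the s-trans (E)-iminium ion and the phenol should add to the open face, which on the usual shielding model gives (R) from the (R)-amine and the (E)-enal. The step needs facial selectivity at a β-carbon whose two substituents differ only as CH3 and CH2OSi, so it depends on the geometric purity of 9 and on ring closure being faster than E/Z exchange through the dienamine and than retro-oxa-Michael reversal; the weakly basic 2-nitrobenzoate, the low temperature and the acidic, para-acetyl-activated phenol are chosen to favour this. Chemoselectivity comes from the substrate: only the 2-OH has an aldehyde in the ortho position, the 4-OH is tied up by a hydrogen bond to the acetyl group, and a methyl ketone is a far poorer aldol acceptor than an aldehyde, so addition at the other oxygen should be a reversible dead end. Because the formyl carbon becomes C4, the linear 6-acetyl-7-hydroxy arrangement follows without ambiguity.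

**Step 6**
Reactants: 12 (R)-6-acetyl-2-[(tert-butyldimethylsilyloxy)methyl]-7-hydroxy-2-methyl-2H-chromene-3-carbaldehyde
Product: 13 (R)-1-[2-[(tert-butyldimethylsilyloxy)methyl]-7-hydroxy-2-methyl-2H-chromen-6-yl]ethan-1-one
Conditions: RhCl(PPh3)3 (1.1 equiv), PhMe, 90 °C, Ar, dark
Reagents that add atoms: none
Why: Tsuji–Wilkinson decarbonylation: the formyl C–H adds oxidatively to monovalent rhodium, CO is extruded and C3–H is formed by reductive elimination with retention of the double bond; the stoichiometric reagent allows a moderate temperature, chosen to limit electrocyclic opening of the chromene, and C2 is not involved.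

**Step 7**
Reactants: 13 (R)-1-[2-[(tert-butyldimethylsilyloxy)methyl]-7-hydroxy-2-methyl-2H-chromen-6-yl]ethan-1-one
Product: 14 (R)-1-[7-hydroxy-2-(hydroxymethyl)-2-methyl-2H-chromen-6-yl]ethan-1-one
Conditions: Bu4NF, AcOH (1:1, 1.5 equiv), THF, 0 °C → rt
Reagents that add atoms: none
Why: Fluoride cleaves the primary silyl ether; buffering with acetic acid keeps the medium close to neutral, so the phenol, the ketone and the chromene should be unaffected.

**Step 8**
Reactants: 15 (E)-ferulic acid
Product: 16 (E)-3-(4-acetoxy-3-methoxyphenyl)prop-2-enoic acid
Conditions: Ac2O, pyridine, rt; then H2O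
Reagents that add atoms: acetic anhydride, CC(=O)OC(C)=O
Why: Phenol O-acetylation; any mixed anhydride formed at the carboxyl group is hydrolysed in the aqueous work-up, leaving the free acid with the phenol masked.

**Step 9**
Reactants: 14 (R)-1-[7-hydroxy-2-(hydroxymethyl)-2-methyl-2H-chromen-6-yl]ethan-1-one; 16 (E)-3-(4-acetoxy-3-methoxyphenyl)prop-2-enoic acid
Product: 17 [(R)-6-acetyl-7-hydroxy-2-methyl-2H-chromen-2-yl]methyl (E)-3-(4-acetoxy-3-methoxyphenyl)prop-2-enoate
Conditions: N,N'-diisopropylcarbodiimide (1.2 equiv), 4-dimethylaminopyridine (0.1 equiv), CH2Cl2, 0 °C → rt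
Reagents that add atoms: none
Why: Steglich esterification: the primary alcohol should be acylated in preference to the C7 phenol, which is hydrogen-bonded to the ortho acetyl group and electron-poor; any aryl ester formed there would be cleaved again in step 10, and C2 is untouched.

**Step 10**
Reactants: 17 [(R)-6-acetyl-7-hydroxy-2-methyl-2H-chromen-2-yl]methyl (E)-3-(4-acetoxy-3-methoxyphenyl)prop-2-enoate
Product: 18 [(R)-6-acetyl-7-hydroxy-2-methyl-2H-chromen-2-yl]methyl (E)-3-(4-hydroxy-3-methoxyphenyl)prop-2-enoate (CNP0375196.1)
Conditions: pyrrolidine (2 equiv), CH2Cl2, 0 °C → rt; aq. NH4Cl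
Reagents that add atoms: none
Why: Aminolysis of an aryl acetate, which has a phenoxide leaving group, should be far faster than aminolysis of or conjugate addition to the electron-rich alkyl cinnamate, so only the phenol acetate is removed.

## Compound list

1 | 5-bromo-2,4-dihydroxybenzaldehyde | O=Cc1cc(Br)c(O)cc1O | starting material
2 | tributyl(1-ethoxyvinyl)stannane | CCCC[Sn](CCCC)(CCCC)C(=C)OCC | starting material
3 | 5-(1-ethoxyvinyl)-2,4-dihydroxybenzaldehyde | CCOC(=C)c1cc(C=O)c(O)cc1O | intermediate (not isolated)
4 | 5-acetyl-2,4-dihydroxybenzaldehyde | CC(=O)c1cc(C=O)c(O)cc1O | intermediate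
5 | 1-(tert-butyldimethylsilyloxy)propan-2-one | CC(=O)CO[Si](C)(C)C(C)(C)C | starting material
6 | triethyl phosphonoacetate | CCOC(=O)CP(=O)(OCC)OCC | starting material
7 | ethyl (E)-4-(tert-butyldimethylsilyloxy)-3-methylbut-2-enoate | CC(C)(C)[Si](C)(C)OC/C(C)=C/C(=O)OCC | intermediate
8 | (E)-4-(tert-butyldimethylsilyloxy)-3-methylbut-2-en-1-ol | CC(C)(C)[Si](C)(C)OC/C(C)=C/CO | intermediate
9 | (E)-4-(tert-butyldimethylsilyloxy)-3-methylbut-2-enal | CC(C)(C)[Si](C)(C)OC/C(C)=C/C=O | intermediate
10 | (2R)-1-[(1E,2E)-4-(tert-butyldimethylsilyloxy)-3-methylbut-2-en-1-ylidene]-2-[diphenyl(trimethylsilyloxy)methyl]pyrrolidin-1-ium 2-nitrobenzoate | CC(C)(C)[Si](C)(C)OC/C(C)=C/C=[N+]1\CCC[C@@H]1C(c1ccccc1)(c1ccccc1)O[Si](C)(C)C.[O-]C(=O)c1ccccc1[N+](=O)[O-] | intermediate (not isolated)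
11 | 5-acetyl-2-[[(2R,3E)-1-(tert-butyldimethylsilyloxy)-4-[(2R)-2-[diphenyl(trimethylsilyloxy)methyl]pyrrolidin-1-yl]-2-methylbut-3-en-2-yl]oxy]-4-hydroxybenzaldehyde | CC(C)(C)[Si](C)(C)OC[C@@](C)(/C=C/N1CCC[C@@H]1C(c1ccccc1)(c1ccccc1)O[Si](C)(C)C)Oc1cc(O)c(C(C)=O)cc1C=O | intermediate (not isolated)
12 | (R)-6-acetyl-2-[(tert-butyldimethylsilyloxy)methyl]-7-hydroxy-2-methyl-2H-chromene-3-carbaldehyde | CC(C)(C)[Si](C)(C)OC[C@@]2(C)C(C=O)=Cc3cc(C(C)=O)c(O)cc3O2 | intermediate
13 | (R)-1-[2-[(tert-butyldimethylsilyloxy)methyl]-7-hydroxy-2-methyl-2H-chromen-6-yl]ethan-1-one | CC(C)(C)[Si](C)(C)OC[C@@]2(C)C=Cc3cc(C(C)=O)c(O)cc3O2 | intermediate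
14 | (R)-1-[7-hydroxy-2-(hydroxymethyl)-2-methyl-2H-chromen-6-yl]ethan-1-one | OC[C@@]2(C)C=Cc3cc(C(C)=O)c(O)cc3O2 | intermediate
15 | (E)-ferulic acid | COc1cc(/C=C/C(=O)O)ccc1O | starting material
16 | (E)-3-(4-acetoxy-3-methoxyphenyl)prop-2-enoic acid | COc1cc(/C=C/C(=O)O)ccc1OC(C)=O | intermediate
17 | [(R)-6-acetyl-7-hydroxy-2-methyl-2H-chromen-2-yl]methyl (E)-3-(4-acetoxy-3-methoxyphenyl)prop-2-enoate | COc1cc(/C=C/C(=O)OC[C@@]2(C)C=Cc3cc(C(C)=O)c(O)cc3O2)ccc1OC(C)=O | intermediate
18 | [(R)-6-acetyl-7-hydroxy-2-methyl-2H-chromen-2-yl]methyl (E)-3-(4-hydroxy-3-methoxyphenyl)prop-2-enoate | COc1cc(/C=C/C(=O)OC[C@@]2(C)C=Cc3cc(C(C)=O)c(O)cc3O2)ccc1O | target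

## Step count and least certain steps

Total: 10 steps. Longest linear sequence: 8 steps (2, 3, 4, 5, 6, 7, 9, 10).

**Step 5 (key step, proposed new method).** The most likely failure is poor facial selectivity: the iminium ion may exchange its E and Z forms through the dienamine faster than it is trapped, and the two β-substituents are of similar size. The second risk is low conversion, because oxa-Michael addition to a fully substituted β-carbon is slow and reversible. The fallback uses known chemistry and sets out from 4 and 9. The base-mediated oxa-Michael–aldol condensation (K2CO3, 1,4-dioxane, reflux), known for salicylaldehydes with β,β-disubstituted enals, would give the racemic aldehyde F1. The conditions of steps 6 and 7 would then give the racemic silyl ether F2 and the racemic alcohol F3. F3 would be resolved by preparative chromatography on a cellulose tris(3,5-dimethylphenylcarbamate) stationary phase; the (R)-enantiomer is 14, where the route is rejoined, and the (S)-enantiomer F4 is set aside.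

**Step 6.** The most likely failure is partial loss of configuration at C2 through reversible electrocyclic ring opening of the chromene at the temperature needed to extrude CO from a hindered enal, or sluggish decarbonylation that forces a higher temperature. The fallback sets out from 12. Hydrogenation of the C3=C4 bond (H2, Pd/C, EtOAc, rt) would give the chromane-3-carbaldehyde F5 as a mixture at C3. Decarbonylation at the chromane level (RhCl(PPh3)3, PhMe, 100 °C), where the ring cannot open electrocyclically, would give the chromane F6. Benzylic dehydrogenation with DDQ (1,4-dioxane, 80 °C), a known way from 2,2-disubstituted chromans to 2H-chromenes, would return to the route at 13.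

**Step 9.** The most likely failure is slow acylation of the neopentyl-type alcohol, which allows rearrangement of the activated acid to an N-acylurea, competing acylation of the C7 phenol, or acetyl transfer from the aryl acetate. The fallback sets out from 14. Acylation with diethylphosphonoacetic acid and N,N'-diisopropylcarbodiimide, a small acid that acylates hindered alcohols readily, would give the phosphonoacetate F7. Horner–Wadsworth–Emmons olefination with 4-acetoxy-3-methoxybenzaldehyde (LiCl, DBU, MeCN, rt) would build the (E)-cinnamate on the substrate and rejoin the route at 17.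

**Step 10.** The most likely failure is loss of the cinnamate ester by aminolysis, or amine addition to the cinnamate double bond, before the acetate is fully cleaved. The fallback changes the protecting group to one removed by fluoride, and sets out from 15 and 14. Silylation of 15 (tert-butyldimethylsilyl chloride, imidazole, DMF) would give the bis-silyl compound F8. Brief selective hydrolysis of its silyl ester (K2CO3, MeOH/H2O, 0 °C) would give the silyl-protected acid F9. Esterification with 14 under the conditions of step 9 would give the ester F10, and buffered fluoride (Bu4NF, AcOH, THF, 0 °C) would rejoin the route at 18.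

## Further compounds

F1 | step 5 | rac-6-acetyl-2-[(tert-butyldimethylsilyloxy)methyl]-7-hydroxy-2-methyl-2H-chromene-3-carbaldehyde | CC(C)(C)[Si](C)(C)OCC1(C)C(C=O)=Cc2cc(C(C)=O)c(O)cc2O1
F2 | step 5 | rac-1-[2-[(tert-butyldimethylsilyloxy)methyl]-7-hydroxy-2-methyl-2H-chromen-6-yl]ethan-1-one | CC(C)(C)[Si](C)(C)OCC1(C)C=Cc2cc(C(C)=O)c(O)cc2O1
F3 | step 5 | rac-1-[7-hydroxy-2-(hydroxymethyl)-2-methyl-2H-chromen-6-yl]ethan-1-one | OCC1(C)C=Cc2cc(C(C)=O)c(O)cc2O1
F4 | step 5 | (S)-1-[7-hydroxy-2-(hydroxymethyl)-2-methyl-2H-chromen-6-yl]ethan-1-one | OC[C@]2(C)C=Cc3cc(C(C)=O)c(O)cc3O2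
F5 | step 6 | (2R)-6-acetyl-2-[(tert-butyldimethylsilyloxy)methyl]-7-hydroxy-2-methylchromane-3-carbaldehyde (both C3 epimers) | CC(C)(C)[Si](C)(C)OC[C@@]1(C)C(C=O)Cc2cc(C(C)=O)c(O)cc2O1
F6 | step 6 | (R)-1-[2-[(tert-butyldimethylsilyloxy)methyl]-7-hydroxy-2-methylchroman-6-yl]ethan-1-one | CC(C)(C)[Si](C)(C)OC[C@@]1(C)CCc2cc(C(C)=O)c(O)cc2O1
F7 | step 9 | [(R)-6-acetyl-7-hydroxy-2-methyl-2H-chromen-2-yl]methyl 2-(diethoxyphosphoryl)acetate | CCOP(=O)(CC(=O)OC[C@@]1(C)C=Cc2cc(C(C)=O)c(O)cc2O1)OCC
F8 | step 10 | tert-butyldimethylsilyl (E)-3-[4-(tert-butyldimethylsilyloxy)-3-methoxyphenyl]prop-2-enoate | COc1cc(/C=C/C(=O)O[Si](C)(C)C(C)(C)C)ccc1O[Si](C)(C)C(C)(C)C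
F9 | step 10 | (E)-3-[4-(tert-butyldimethylsilyloxy)-3-methoxyphenyl]prop-2-enoic acid | COc1cc(/C=C/C(=O)O)ccc1O[Si](C)(C)C(C)(C)C
F10 | step 10 | [(R)-6-acetyl-7-hydroxy-2-methyl-2H-chromen-2-yl]methyl (E)-3-[4-(tert-butyldimethylsilyloxy)-3-methoxyphenyl]prop-2-enoate | COc1cc(/C=C/C(=O)OC[C@@]2(C)C=Cc3cc(C(C)=O)c(O)cc3O2)ccc1O[Si](C)(C)C(C)(C)C
A1 | alternative 1 | (S)-2-[(tert-butyldimethylsilyloxy)methyl]-7-methoxy-2-methylchroman-3-one | CC(C)(C)[Si](C)(C)OC[C@@]2(C)C(=O)Cc3ccc(OC)cc3O2
A2 | alternative 1 | (S)-2-[(tert-butyldimethylsilyloxy)methyl]-6-methoxy-2-methylbenzofuran-3(2H)-one | CC(C)(C)[Si](C)(C)OC[C@]1(C)Oc2cc(OC)ccc2C1=O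
A3 | alternative 1 | trimethylsilyldiazomethane | C[Si](C)(C)C=[N+]=[N-]
A4 | alternative 1 | scandium tris(trifluoromethanesulfonate), Sc(OTf)3 | [Sc+3].[O-]S(=O)(=O)C(F)(F)F.[O-]S(=O)(=O)C(F)(F)F.[O-]S(=O)(=O)C(F)(F)F
A5 | alternative 2 | (R)-6-acetyl-2-[(tert-butyldimethylsilyloxy)methyl]-7-hydroxy-2-methylchroman-4-one | CC(C)(C)[Si](C)(C)OC[C@@]2(C)CC(=O)c3cc(C(C)=O)c(O)cc3O2
A6 | alternative 2 | 4,6-diacetylresorcinol | CC(=O)c1cc(C(C)=O)c(O)cc1O
A7 | alternative 3 | (R)-1-[2-[(tert-butyldimethylsilyloxy)methyl]-7-(methoxymethoxy)-2-methyl-2H-chromen-6-yl]ethan-1-one | CC(C)(C)[Si](C)(C)OC[C@@]2(C)C=Cc3cc(C(C)=O)c(OCOC)cc3O2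
A8 | alternative 3 | 1-[5-bromo-4-fluoro-2-(methoxymethoxy)phenyl]ethan-1-one | CC(=O)c1cc(Br)c(F)cc1OCOC
A9 | alternative 3 | (R)-5-[(tert-butyldimethylsilyloxy)methyl]-5-methyl-1,2-oxaborol-2(5H)-ol | CC(C)(C)[Si](C)(C)OC[C@@]1(C)C=CB(O)O1
A10 | alternative 3 | [1,1'-bis(diphenylphosphino)ferrocene]dichloropalladium, Pd(dppf)Cl2 | Cl[Pd]Cl.[Fe+2].C1=C[C-](C=C1)P(c1ccccc1)c1ccccc1.C1=C[C-](C=C1)P(c1ccccc1)c1ccccc1
A11 | alternative 3 | caesium carbonate, Cs2CO3 | [Cs+].[Cs+].[O-]C([O-])=O
A12 | alternative 3 | (R)-1-(tert-butyldimethylsilyloxy)-2-methylbut-3-yn-2-ol | CC(C)(C)[Si](C)(C)OC[C@](C)(O)C#C
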